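The decision is to count equivalents spent and not to chase concentrations.

| flask | starting material | reagent | capture agent | remark | time |
|---|---|---|---|---|---|
| west | 0.43 M | 0.70 equiv | 0.043 M | run made earlier |  |
| north | 0.43 M | 1.6 equiv | 0.043 M | run made earlier |  |
| east | 0.43 M | 1.05 equiv | 0.021 M | run made earlier |  |
| flask | 0.43 M | 1.05 equiv | 0.0430 M |  | 15 d |

| run | time / d | target / % | isomer of the product A / % |
|---|---|---|---|
| west | 3.00 | 33.3 | 1.2 |
| west | 6.00 | 31.6 | 2.8 |
| west | 10.0 | 29.7 | 4.8 |
| west | 12.0 | 29.7 | 7.9 |
| north | 1.04 | 47.9 | 1.1 |
| north | 2.00 | 55.1 | 2.4 |
| north | 5.00 | 52.0 | 5.5 |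
| north | 12.0 | 48.7 | 9.2 |
| east | 3.00 | 50.3 | 2.3 |
| east | 6.00 | 49.3 | 2.3 |
| east | 10.0 | 45.5 | 8.2 |
| east | 12.0 | 46.6 | 10.6 |

(standard deviation of a reading: 1 percentage point)

1. share of target in target plus isomer of the product A at 2.0 h
2. share of target in target plus isomer of the product A at 15 d
3. which of target and isomer of the product A there is more of at 15 d

- a reading or a percentage of target counts all its forms, free or not

Spending starts fast: the north run already shows 49.0% target plus isomer of the product A at 1.04 d, against 57.9% at 12.0 d. Taking the rate as proportional to both partners, two factors slow it in the flask. With 0.5 of the starting material left, the starting-material factor is 0.5 and the reagent factor 0.524, together 0.262 of the first rate. With 10.0% left, they are 0.100 and 0.143, together 0.0143. Once one equivalent is spent, the balance leaves 4.76% of the reagent charge, free and bound forms together, so starting material is the limiting reagent.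

The west run, short of reagent, gives the yield per equivalent spent, target plus isomer of the product A per equivalent of reagent used up: 53.7%, as a reading. The flask should therefore hold 53.7% in the two. Isomer of the product A, taken at the east run's average pace, reaches 13.2%, so this reckoning gives a share of 75.3% at 15 d.

The forecast gives 99.5% at 2.0 h and 76% at 15 d, slightly above that share, within 70% to 82%: “Target still leads at 15 d”.

The flask gives 98.1% and 77.7%, with target at 42.6%, more than the 12.2% of isomer of the product A; the two sum to 54.8%.

    starting material + reagent → open intermediate + released group (k = 1.70 /M/h)
    open intermediate ⇌ target (K = 1.30, k = 0.0560 /h)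
    target ⇌ isomer of the product B (K = 0.160, k = 0.0660 /h)
    reagent + target ⇌ idle adduct, settled at all times (K = 1.20 /M)
    open intermediate ⇌ isomer of the product A (K = 3.10, k = 0.00100 /h)
    open intermediate + capture agent → trapped intermediate (k = 0.0210 /M/h)

Starting material has an early half-life of 0.072 d in the flask, much shorter than the 21.8 d relaxation half-life of open intermediate and isomer of the product A by the step between those two alone. At 15 d the flask holds 0% starting material and still 31.7% open intermediate.

With 0.420 equiv of reagent, the yield per equivalent spent gives 22.6% in the neighbour. Its computed sum is 22.3%, with 0% reagent and 58.0% starting material left.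

(The runs stem from a simulated flask with made-up constants, and the scatter is random.)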